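The readings come from a simulation on assumed constants.

The fading of D was slow: Tuesday's run read 91.2 % D after 3.00 h and still held 36.8 % after 40.0 h.

in all of them: G 5 mol%; J 20 mol%

| run | Q | L | X | remark | time |
|---|---|---|---|---|---|
| Tuesday's | 0.050 M | 1.5 equiv | 2.5 mM | run made earlier |  |
| Wednesday's | 0.025 M | 1.5 equiv | 2.5 mM | run made earlier |  |
| Sunday's | 0.038 M | 1.5 equiv | 2.5 mM | run made earlier |  |
| Thursday's | 0.050 M | 2.2 equiv | 2.5 mM | run made earlier |  |
| maple | 0.050 M | 1.50 equiv | 2.50 mM | everything together in a closed stirred flask, run for 40 h | 40 h |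
| oak | 0.050 M | 1.50 equiv (fed, over 40.0 h) | 2.50 mM | a stirred flask in which L is dosed at a steady rate over 40.0 h without added volume, worked up at 40 h | 40 h |
| larch | 0.050 M | 1.50 equiv | 2.50 mM | one stirred flow tank at steady state, fed with the mixture as stated, mean residence time 200 h |  |
| elm | 0.050 M | 1.50 equiv | 2.50 mM | a single well-mixed tank run continuously and read at steady state, 40 h in it on average |  |

| run | time / h | D / % | E / % |
|---|---|---|---|
| Tuesday's | 3.00 | 91.2 | 6.2 |
| Tuesday's | 5.00 | 85.1 | 11.6 |
| Tuesday's | 8.00 | 77.6 | 18.5 |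
| Tuesday's | 12.0 | 69.8 | 27.2 |
| Tuesday's | 15.0 | 64.8 | 31.8 |
| Tuesday's | 25.0 | 51.0 | 45.1 |
| Tuesday's | 40.0 | 36.8 | 57.8 |
| Wednesday's | 5.00 | 93.5 | 3.9 |
| Wednesday's | 10.0 | 89.0 | 5.3 |
| Wednesday's | 15.0 | 85.8 | 9.0 |
| Wednesday's | 20.0 | 81.5 | 12.7 |
| Wednesday's | 25.0 | 77.0 | 15.0 |
| Wednesday's | 30.0 | 73.9 | 18.3 |
| Sunday's | 1.50 | 83.2 | 1.0 |
| Sunday's | 5.00 | 90.6 | 7.0 |
| Sunday's | 10.0 | 81.6 | 14.9 |
| Sunday's | 15.0 | 74.6 | 19.9 |
| Sunday's | 20.0 | 68.0 | 25.3 |
| Sunday's | 25.0 | 63.2 | 31.0 |
| Sunday's | 30.0 | 59.4 | 34.8 |
| Thursday's | 6.00 | 77.4 | 21.1 |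
| Thursday's | 12.0 | 60.1 | 36.3 |
| Thursday's | 20.0 | 43.5 | 50.5 |
| Thursday's | 25.0 | 36.2 | 58.7 |
| Thursday's | 30.0 | 31.5 | 64.1 |

(readings scatter by 0.5 percentage points)

- the stated concentrations are those of everything mixed, before any reaction; amounts are the same in each set-up
- the numbers in the tables scatter by 0.5 percentage points (one standard deviation)
- the feed brings no volume worth counting
- the earlier runs were made in a closed, stirred flask

1. order of the set-ups by the amount of D at the outlet or at the end, in percent of the Q put in, highest first (maple / oak / larch / elm)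
2. amount of D at the outlet or at the end, in percent of the Q put in, maple
3. amount of D at the outlet or at the end, in percent of the Q put in, oak
4. amount of D at the outlet or at the end, in percent of the Q put in, larch
5. amount of D at the outlet or at the end, in percent of the Q put in, elm

Q is the limiting reagent, and I took each E to cost one L, so the balance reads: L present = L put in so far, minus E. I divided the hourly fall of ln[D], its pseudo-first-order rate, by the mean [L] over the same stretch. Tuesday's readings from 15.0 h to 40.0 h gave 0.430 L mol⁻¹ h⁻¹, and Thursday's from 12.0 h to 30.0 h gave 0.423 L mol⁻¹ h⁻¹. I carried their mean, 0.427 L mol⁻¹ h⁻¹, as the fade constant: at Tuesday's charges of Q, G, J and X, the fade rate of D is this constant times [L]. Maple, oak, larch and elm have those charges. D and E together read 94.6 % on Tuesday at 40.0 h, and I took that as D's starting stock.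

Maple repeats Tuesday's recipe and starts at a fade rate of 0.0320 h⁻¹. Oak starts with no L, and before any loss of L its fade rate climbs with the feed towards that value, so it averages half of it. Over 40.0 h that makes 0.640 of accumulated fade. E also eats L. I let E grow with time squared, which averages a third of its end value, and this slows oak by a further factor 0.801. The accumulated fade drops to 0.513, and I reckoned oak's final D near 56.7 %.

The forecast, which held that “L is used up one-for-one with E”, integrated stepwise and gave oak 57.3 %, a little above my figure. It gave maple 36.8 %, larch 22.5 % and elm 50 %, in the order oak > elm > maple > larch.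

The flasks gave oak > elm > maple > larch: maple 37.2 %, oak 57.6 %, larch 22.8 %, elm 50.7 %.

    L + J + D → J + E (k = 41.2 L² mol⁻² h⁻¹)
    D + X → Z (k = 2.56 L mol⁻¹ h⁻¹)
    Q + G → G + D (k = 671 L mol⁻¹ h⁻¹)

In oak the half-life of Q by the G step was 0.41 h at 0.414 h, while that of D by the L step was far longer, 30 h at 40.0 h, and the fade constant with oak's 75 % of its L charge puts that half-life at 28.9 h. In larch, a steady tank where D is the stock divided by one plus fade rate times residence time, the constant with 72.6 % E at the outlet and 200 h on average gives 22.0 %, and larch held 22.8 %.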